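The route rests on cutting the lactone C–O bond between the ring D oxygen and C-2, the ring A methylene next to the side-chain carbon C-3. In one operation a photolysed N-iodoamide of the C-3 acetamide chain abstracts hydrogen from C-2 (1,5-shift) and the amide oxygen closes ring D, creating the C-2 stereocentre. The step exploits that C-2 is the only hydrogen-bearing carbon γ to the amide carbonyl: the other γ-carbon, C-4 at the ring A/B fusion, is a fully substituted carbinol carbon. The precursor is the 5-6-7 tricycle (rings A, B, C) with the ring C epoxide in place, a primary acetamide on C-3, the C-4 hydroxyl as TMS ether and the C-17 hydroxyl as TBS ether.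

Key step: step 15

Remark (numbering): tricyclic compounds carry cyathane locants (ring A: C-1, C-2, C-3, C-4, C-9; ring B: C-4 to C-9; ring C: C-5, C-6, C-10 to C-14; C-15 on C-12, C-16 on C-6, C-17 on C-9, side chain C-18/C-20 on C-3, C-19 being the exocyclic methylene); β is the face of C-17 and H-5, α the face of C-16 and the 4-hydroxyl; bicyclic ketones carry benzo[7]annulene locants.
Remark (design): the C-17 oxygen is carried through the key step as a TBS ether and acetylated last, because an acetate would survive neither ester aminolysis nor lactone enolate formation; the tertiary 4-hydroxyl is capped as a TMS ether so that no hypoiodite can form.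
Remark (assumption): the ring-fusion centre next to the ketone is set by equilibration in step 5; the trans-fused ketone is taken to be the more stable epimer, and the cis epimer is recycled.

Step 1
Reactants: 1 3-ethoxycyclohex-2-en-1-one; 2 allylmagnesium bromide
Product: 4 3-(prop-2-en-1-yl)cyclohex-2-en-1-one, via bromomagnesium alkoxide adduct 3 (not isolated)
Conditions: THF, 0 °C; then 1 M HCl, 0 °C
Reagents that add atoms: water O
Why: Stork–Danheiser enone transposition: 1,2-addition of the Grignard reagent to the vinylogous ester and acid-induced loss of ethanol from the tertiary allylic alcohol should give the 3-substituted cyclohexenone, and no stereocentre is formed.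

Step 2
Reactants: 4 3-(prop-2-en-1-yl)cyclohex-2-en-1-one
Product: 6 (S)-trimethyl{[3-methyl-3-(prop-2-en-1-yl)cyclohex-1-en-1-yl]oxy}silane, via dimethylaluminium enolate 5 (not isolated)
Conditions: AlMe3, Cu(O2CC4H3S) (copper thiophene-2-carboxylate, 2 mol%), chiral biphenol-based phosphoramidite with a C2-symmetric bis(1-arylethyl)amine (4 mol%), Et2O, −30 °C; then TMSOTf, 0 °C
Reagents that add atoms: trimethylaluminium C[Al](C)C; trimethylsilyl trifluoromethanesulfonate C[Si](C)(C)OS(=O)(=O)C(F)(F)F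
Why: Copper-catalysed asymmetric conjugate addition of a methylaluminium reagent to a β-substituted cyclohexenone should create the quaternary carbon with the S configuration (face selection by the chiral phosphoramidite–copper complex, ligand enantiomer chosen accordingly), and O-silylation of the aluminium enolate fixes the enolate regiochemistry for the next C–C bond.

Step 3
Reactants: 6 (S)-trimethyl{[3-methyl-3-(prop-2-en-1-yl)cyclohex-1-en-1-yl]oxy}silane; 7 methyl vinyl ketone
Product: 8 (2RS,3S)-3-methyl-2-(3-oxobutyl)-3-(prop-2-en-1-yl)cyclohexan-1-one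
Conditions: BF3·OEt2, iPrOH, CH2Cl2, −78 °C
Reagents that add atoms: none
Why: Mukaiyama–Michael addition of the silyl enol ether to BF3-activated methyl vinyl ketone should alkylate the enol carbon next to the quaternary centre, the new α-stereocentre forming as a mixture that is corrected by equilibration in step 5.

Step 4
Reactants: 8 (2RS,3S)-3-methyl-2-(3-oxobutyl)-3-(prop-2-en-1-yl)cyclohexan-1-one
Product: 9 (2RS,3S)-3-methyl-2-(3-methylbut-3-en-1-yl)-3-(prop-2-en-1-yl)cyclohexan-1-one
Conditions: Ph3PCH3Br, KOtBu (1.1 equiv), THF, −78 → 0 °C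
Reagents that add atoms: methyltriphenylphosphonium bromide C[P+](c1ccccc1)(c1ccccc1)c1ccccc1.[Br-]
Why: Wittig methylenation with a slight excess of ylide should convert the unhindered methyl ketone only, since the ring ketone sits between a tertiary and a quaternary carbon.

Step 5
Reactants: 9 (2RS,3S)-3-methyl-2-(3-methylbut-3-en-1-yl)-3-(prop-2-en-1-yl)cyclohexan-1-one
Product: 11 (4aS,9aS)-4a,7-dimethyl-2,3,4,4a,5,8,9,9a-octahydro-1H-benzo[7]annulen-1-one, via ring-closed ketone epimer mixture 10 (not isolated)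
Conditions: second-generation Grubbs catalyst (3 mol%), CH2Cl2, 40 °C; then NaOMe (catalytic), MeOH, 25 °C; chromatography, cis epimer resubmitted to NaOMe
Reagents that add atoms: none
Why: Ring-closing metathesis of the allyl group with the 1,1-disubstituted alkene should close the trisubstituted cycloheptene, and methoxide equilibration of C-9a, the only stereocentre α to the ketone, should enrich the trans-fused ketone (seven-membered ring attached by two equatorial bonds), the separated cis epimer being recycled through the same equilibrium.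

Step 6
Reactants: 11 (4aS,9aS)-4a,7-dimethyl-2,3,4,4a,5,8,9,9a-octahydro-1H-benzo[7]annulen-1-one
Product: 15 (4aS,9aS)-4a,7-dimethyl-2-methylidene-2,3,4,4a,5,8,9,9a-octahydro-1H-benzo[7]annulen-1-one, via lithium enolate 12 (not isolated), via Mannich base 13 (not isolated), via trimethylammonium iodide 14 (not isolated)
Conditions: LiN(iPr)2, THF, −78 °C; Me2N=CH2+ I−, −78 → 25 °C; then MeI, CH2Cl2, 25 °C; then NaHCO3 (aq), 25 °C
Reagents that add atoms: N,N-dimethylmethyleneiminium iodide C[N+](C)=C.[I-]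
Why: Kinetic deprotonation removes a proton from the C-2 methylene and not from the hindered ring-fusion methine, so Mannich aminomethylation, N-methylation and E1cB loss of trimethylamine should give the 2-methylidene ketone without touching C-9a.

Step 7
Reactants: 15 (4aS,9aS)-4a,7-dimethyl-2-methylidene-2,3,4,4a,5,8,9,9a-octahydro-1H-benzo[7]annulen-1-one; 16 (1,3-dioxolan-2-ylmethyl)magnesium bromide
Product: 18 (2S,4aS,9aS)-2-[2-(1,3-dioxolan-2-yl)ethyl]-2-(hydroxymethyl)-4a,7-dimethyl-2,3,4,4a,5,8,9,9a-octahydro-1H-benzo[7]annulen-1-one, via bromomagnesium enolate 17 (not isolated)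
Conditions: CuBr·SMe2 (10 mol%), THF, −40 °C; then CH2O (gas, from paraformaldehyde), −78 °C; NH4Cl (aq)
Reagents that add atoms: formaldehyde C=O
Why: Copper-catalysed conjugate addition of the Grignard reagent to the exocyclic enone forms the C-1/C-2 enolate regiospecifically, and its aldol reaction with formaldehyde should take place by axial attack on the β face (chair-like transition state of the trans-fused enolate, the α face requiring a twist-boat), which sets the quaternary C-2 with the hydroxymethyl group axial and the acetal chain equatorial.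

Step 8
Reactants: 18 (2S,4aS,9aS)-2-[2-(1,3-dioxolan-2-yl)ethyl]-2-(hydroxymethyl)-4a,7-dimethyl-2,3,4,4a,5,8,9,9a-octahydro-1H-benzo[7]annulen-1-one
Product: 19 (2S,4aS,9aS)-2-{[(tert-butyldimethylsilyl)oxy]methyl}-2-[2-(1,3-dioxolan-2-yl)ethyl]-4a,7-dimethyl-2,3,4,4a,5,8,9,9a-octahydro-1H-benzo[7]annulen-1-one
Conditions: TBSOTf, 2,6-lutidine, CH2Cl2, −78 → 0 °C
Reagents that add atoms: tert-butyldimethylsilyl trifluoromethanesulfonate CC(C)(C)[Si](C)(C)OS(=O)(=O)C(F)(F)F
Why: Silylation with a silyl triflate and a hindered pyridine base protects the neopentyl primary alcohol without enolisation, which blocks retro-aldol cleavage and any hemiacetal or oxa-Michael closure onto the side chain later on.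

Step 9
Reactants: 19 (2S,4aS,9aS)-2-{[(tert-butyldimethylsilyl)oxy]methyl}-2-[2-(1,3-dioxolan-2-yl)ethyl]-4a,7-dimethyl-2,3,4,4a,5,8,9,9a-octahydro-1H-benzo[7]annulen-1-one
Product: 20 3-[(2S,4aS,9aS)-2-{[(tert-butyldimethylsilyl)oxy]methyl}-4a,7-dimethyl-1-oxo-2,3,4,4a,5,8,9,9a-octahydro-1H-benzo[7]annulen-2-yl]propanal
Conditions: PPTS (catalytic), acetone/H2O (9:1), 55 °C
Reagents that add atoms: water O
Why: Acid-catalysed acetal hydrolysis (transacetalisation in wet acetone) frees the aldehyde under conditions that the hindered primary TBS ether and the trisubstituted alkene tolerate.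

Step 10
Reactants: 20 3-[(2S,4aS,9aS)-2-{[(tert-butyldimethylsilyl)oxy]methyl}-4a,7-dimethyl-1-oxo-2,3,4,4a,5,8,9,9a-octahydro-1H-benzo[7]annulen-2-yl]propanal; 21 triethyl phosphonoacetate
Product: 23 ethyl (2E)-5-[(2R,4aS,9aS)-2-{[(tert-butyldimethylsilyl)oxy]methyl}-4a,7-dimethyl-1-oxo-2,3,4,4a,5,8,9,9a-octahydro-1H-benzo[7]annulen-2-yl]pent-2-enoate, via sodium phosphonate anion 22 (not isolated)
Conditions: NaH, THF, 0 °C
Reagents that add atoms: none
Why: Horner–Wadsworth–Emmons olefination of the aldehyde with the preformed sodium phosphonate should give the E-enoate, the hindered α-quaternary ketone being inert and no free base being present to epimerise C-9a (the change of the C-2 descriptor from S to R is formal).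

Step 11
Reactants: 23 ethyl (2E)-5-[(2R,4aS,9aS)-2-{[(tert-butyldimethylsilyl)oxy]methyl}-4a,7-dimethyl-1-oxo-2,3,4,4a,5,8,9,9a-octahydro-1H-benzo[7]annulen-2-yl]pent-2-enoate
Product: 24 ethyl 17-(tert-butyldimethylsilyloxy)-4α-hydroxy-19-norcyath-12-en-20-oate
Conditions: SmI2 (2.5 equiv), HMPA, t-BuOH, THF, −78 → 0 °C
Reagents that add atoms: none
Why: SmI2 ketyl–olefin reductive cyclisation (5-exo-trig): the ketyl carbon C-4 should bond to the enoate β-carbon along the equatorial trajectory, because the axial trajectory is blocked by the syn-axial C-16 methyl, which gives the trans-fused hydrindane with an axial 4α-hydroxyl, and the usual anti arrangement of the O–Sm group and the ester-bearing alkene terminus in the transition state puts the CH2CO2Et arm on C-3 trans to that hydroxyl (3β).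

Step 12
Reactants: 24 ethyl 17-(tert-butyldimethylsilyloxy)-4α-hydroxy-19-norcyath-12-en-20-oate
Product: 25 17-(tert-butyldimethylsilyloxy)-4α-hydroxy-19-norcyath-12-en-20-amide
Conditions: AlMe3, NH4Cl, toluene, 50 °C
Reagents that add atoms: ammonium chloride [NH4+].[Cl-]
Why: Weinreb-type aminolysis by the aluminium amide formed from AlMe3 and NH4Cl should convert the unhindered ethyl ester directly into the primary amide, the silyl ether and the alkene being inert and the tertiary alcohol being carried as its aluminium alkoxide.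

Step 13
Reactants: 25 17-(tert-butyldimethylsilyloxy)-4α-hydroxy-19-norcyath-12-en-20-amide
Product: 26 17-(tert-butyldimethylsilyloxy)-4α-(trimethylsilyloxy)-19-norcyath-12-en-20-amide
Conditions: N-(trimethylsilyl)imidazole, DMF, 60 °C
Reagents that add atoms: N-(trimethylsilyl)imidazole C[Si](C)(C)n1ccnc1
Why: O-silylation with N-(trimethylsilyl)imidazole, a reagent that silylates hindered tertiary alcohols but not amides, caps the 4α-hydroxyl so that no hypoiodite or alkoxy radical can form in step 15.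

Step 14
Reactants: 26 17-(tert-butyldimethylsilyloxy)-4α-(trimethylsilyloxy)-19-norcyath-12-en-20-amide
Product: 27 17-(tert-butyldimethylsilyloxy)-12β,13β-epoxy-4α-(trimethylsilyloxy)-19-norcyathan-20-amide
Conditions: mCPBA, NaHCO3 (buffer), CH2Cl2, 0 °C
Reagents that add atoms: 3-chloroperoxybenzoic acid OOC(=O)c1cccc(Cl)c1
Why: Prilezhaev epoxidation of the only alkene should occur on the β face of the cycloheptene, away from the axial C-16 methyl on the neighbouring ring-fusion carbon, giving the 12β,13β-epoxide, with NaHCO3 protecting the TMS ether from the acid by-product.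

Step 15
Reactants: 27 17-(tert-butyldimethylsilyloxy)-12β,13β-epoxy-4α-(trimethylsilyloxy)-19-norcyathan-20-amide
Product: 31 17-(tert-butyldimethylsilyloxy)-12β,13β-epoxy-4α-(trimethylsilyloxy)-19-norcyathan-20,2β-olide, via N-iodoamide 28 (not isolated), via 2-iodo amide 29 (not isolated), via iminolactone 30 (not isolated)
Conditions: PhI(OAc)2 (2.5 equiv), I2 (1 equiv), NaHCO3 (solid buffer), CH2Cl2, hν (tungsten lamp), 25 °C; then Na2S2O3 (aq); then AcOH/NaOAc buffer (pH 5), THF/H2O, 25 °C
Reagents that add atoms: water O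
Why: PhI(OAc)2 and I2 generate acetyl hypoiodite, which N-iodinates the primary amide; light cleaves the N–I bond and the amidyl radical abstracts a hydrogen from C-2 through a six-membered transition state (1,5-hydrogen transfer), the C-2 radical is trapped by iodine, and the amide oxygen displaces iodide to give an iminolactone that buffered water hydrolyses to the lactone. The closest known reaction is the Hofmann–Löffler–Freytag-type γ-lactonisation of N-iodoamides. Ring D closes through oxygen in a 5-exo-tet mode. The new C-2 stereocentre is controlled by the ring system: a γ-lactone fused to the cyclopentane can only be cis, so oxygen enters on the β face next to the C-3 side chain, and an iodide that cannot be displaced from the back is ionised after oxidation at iodine by the excess reagent and collapses to the same product. The step needs site selectivity among the C–H bonds within reach and chemoselectivity towards the other functional groups: C-4, the second γ-carbon, carries no hydrogen, a shift from C-1 or C-5 would need a larger cyclic transition state, both oxygens are silylated so that no hypoiodite forms, and the alkene has already been converted into the epoxide, which the solid NaHCO3 shields from acid.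

Step 16
Reactants: 31 17-(tert-butyldimethylsilyloxy)-12β,13β-epoxy-4α-(trimethylsilyloxy)-19-norcyathan-20,2β-olide
Product: 35 17-(tert-butyldimethylsilyloxy)-12β,13β-epoxy-4α-(trimethylsilyloxy)cyath-18(19)-en-20,2β-olide, via lithium enolate 32 (not isolated), via Mannich base 33 (not isolated), via trimethylammonium iodide 34 (not isolated)
Conditions: LiN(iPr)2, THF, −78 °C; Me2N=CH2+ I−, −78 → 0 °C; then MeI, MeOH, 25 °C; then NaHCO3 (aq), 25 °C
Reagents that add atoms: N,N-dimethylmethyleneiminium iodide C[N+](C)=C.[I-]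
Why: Lactone enolate Mannich reaction followed by N-methylation and elimination of trimethylamine (α-methylenation through the Mannich base) should install the exocyclic methylene, the lactone α-CH2 being the only acidic position now that the primary oxygen is a silyl ether and not an ester.

Step 17
Reactants: 35 17-(tert-butyldimethylsilyloxy)-12β,13β-epoxy-4α-(trimethylsilyloxy)cyath-18(19)-en-20,2β-olide
Product: 36 12β,13β-epoxy-4α,17-dihydroxycyath-18(19)-en-20,2β-olide
Conditions: TBAF, AcOH, THF, 0 → 25 °C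
Reagents that add atoms: none
Why: Fluoride-induced desilylation buffered with acetic acid should cleave both silyl ethers while the epoxide, the lactone and its Michael-acceptor methylene group stay intact.

Step 18
Reactants: 36 12β,13β-epoxy-4α,17-dihydroxycyath-18(19)-en-20,2β-olide
Product: 37 17-acetoxy-12β,13β-epoxy-4α-hydroxycyath-18(19)-en-20,2β-olide (CNP0214540.1)
Conditions: Ac2O, pyridine, DMAP (catalytic), CH2Cl2, 0 °C
Reagents that add atoms: acetic anhydride CC(=O)OC(C)=O
Why: Acylation with acetic anhydride and pyridine should esterify only the primary alcohol, since the tertiary 4α-hydroxyl is flanked by one quaternary and two tertiary carbons and is syn-axial to the C-16 methyl.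

Compound list
1 | 3-ethoxycyclohex-2-en-1-one | CCOC1=CC(=O)CCC1 | starting material
2 | allylmagnesium bromide | C=CC[Mg]Br | starting material
3 | bromomagnesium 1-allyl-3-ethoxycyclohex-2-en-1-olate (racemic) | CCOC1=CC(CC=C)(O[Mg]Br)CCC1 | intermediate
4 | 3-(prop-2-en-1-yl)cyclohex-2-en-1-one | C=CCC1=CC(=O)CCC1 | intermediate
5 | dimethylaluminium (S)-3-methyl-3-(prop-2-en-1-yl)cyclohex-1-en-1-olate | C[Al](C)OC1=C[C@](C)(CC=C)CCC1 | intermediate
6 | (S)-trimethyl{[3-methyl-3-(prop-2-en-1-yl)cyclohex-1-en-1-yl]oxy}silane | C[Si](C)(C)OC1=C[C@](C)(CC=C)CCC1 | intermediate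
7 | methyl vinyl ketone | CC(=O)C=C | starting material
8 | (2RS,3S)-3-methyl-2-(3-oxobutyl)-3-(prop-2-en-1-yl)cyclohexan-1-one (C-2 epimers) | O=C1CCC[C@@](C)(CC=C)C1CCC(C)=O | intermediate
9 | (2RS,3S)-3-methyl-2-(3-methylbut-3-en-1-yl)-3-(prop-2-en-1-yl)cyclohexan-1-one (C-2 epimers) | O=C1CCC[C@@](C)(CC=C)C1CCC(C)=C | intermediate
10 | (4aS,9aRS)-4a,7-dimethyl-2,3,4,4a,5,8,9,9a-octahydro-1H-benzo[7]annulen-1-one (ring-fusion epimers) | O=C1CCC[C@@]2(C)CC=C(C)CCC21 | intermediate
11 | (4aS,9aS)-4a,7-dimethyl-2,3,4,4a,5,8,9,9a-octahydro-1H-benzo[7]annulen-1-one (trans-fused; 9a-H β, 4a-Me α) | O=C1CCC[C@@]2(C)CC=C(C)CC[C@@H]21 | intermediate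
12 | lithium C-1/C-2 enolate of 11 | [Li]OC1=CCC[C@@]2(C)CC=C(C)CC[C@@H]21 | intermediate
13 | (4aS,9aS)-2-[(dimethylamino)methyl]-4a,7-dimethyl-2,3,4,4a,5,8,9,9a-octahydro-1H-benzo[7]annulen-1-one (C-2 epimers) | O=C1C(CN(C)C)CC[C@@]2(C)CC=C(C)CC[C@@H]21 | intermediate
14 | methiodide of 13 (trimethylammonium iodide) | O=C1C(C[N+](C)(C)C)CC[C@@]2(C)CC=C(C)CC[C@@H]21.[I-] | intermediate
15 | (4aS,9aS)-4a,7-dimethyl-2-methylidene-2,3,4,4a,5,8,9,9a-octahydro-1H-benzo[7]annulen-1-one | O=C1C(=C)CC[C@@]2(C)CC=C(C)CC[C@@H]21 | intermediate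
16 | (1,3-dioxolan-2-ylmethyl)magnesium bromide | Br[Mg]CC1OCCO1 | starting material
17 | bromomagnesium C-1/C-2 enolate of (4aS,9aS)-2-[2-(1,3-dioxolan-2-yl)ethyl]-4a,7-dimethyl-octahydrobenzo[7]annulen-1-one | Br[Mg]OC1=C(CCC2OCCO2)CC[C@@]3(C)CC=C(C)CC[C@@H]31 | intermediate
18 | (2S,4aS,9aS)-2-[2-(1,3-dioxolan-2-yl)ethyl]-2-(hydroxymethyl)-4a,7-dimethyl-2,3,4,4a,5,8,9,9a-octahydro-1H-benzo[7]annulen-1-one (CH2OH axial, β) | O=C1[C@](CO)(CCC2OCCO2)CC[C@@]3(C)CC=C(C)CC[C@@H]31 | intermediate
19 | (2S,4aS,9aS)-2-{[(tert-butyldimethylsilyl)oxy]methyl}-2-[2-(1,3-dioxolan-2-yl)ethyl]-4a,7-dimethyl-2,3,4,4a,5,8,9,9a-octahydro-1H-benzo[7]annulen-1-one | O=C1[C@](CO[Si](C)(C)C(C)(C)C)(CCC2OCCO2)CC[C@@]3(C)CC=C(C)CC[C@@H]31 | intermediate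
20 | 3-[(2S,4aS,9aS)-2-{[(tert-butyldimethylsilyl)oxy]methyl}-4a,7-dimethyl-1-oxo-2,3,4,4a,5,8,9,9a-octahydro-1H-benzo[7]annulen-2-yl]propanal | O=C1[C@](CO[Si](C)(C)C(C)(C)C)(CCC=O)CC[C@@]2(C)CC=C(C)CC[C@@H]21 | intermediate
21 | triethyl phosphonoacetate | CCOC(=O)CP(=O)(OCC)OCC | starting material
22 | sodium salt of triethyl phosphonoacetate | CCOC(=O)[CH-]P(=O)(OCC)OCC.[Na+] | intermediate
23 | ethyl (2E)-5-[(2R,4aS,9aS)-2-{[(tert-butyldimethylsilyl)oxy]methyl}-4a,7-dimethyl-1-oxo-2,3,4,4a,5,8,9,9a-octahydro-1H-benzo[7]annulen-2-yl]pent-2-enoate | O=C1[C@](CO[Si](C)(C)C(C)(C)C)(CC/C=C/C(=O)OCC)CC[C@@]2(C)CC=C(C)CC[C@@H]21 | intermediate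
24 | ethyl 17-(tert-butyldimethylsilyloxy)-4α-hydroxy-19-norcyath-12-en-20-oate (3β-CH2CO2Et, 5β-H, 6α-Me, 9β-CH2OTBS) | CCOC(=O)C[C@H]1CC[C@]2(CO[Si](C)(C)C(C)(C)C)CC[C@@]3(C)CC=C(C)CC[C@@H]3[C@@]12O | intermediate
25 | 17-(tert-butyldimethylsilyloxy)-4α-hydroxy-19-norcyath-12-en-20-amide | NC(=O)C[C@H]1CC[C@]2(CO[Si](C)(C)C(C)(C)C)CC[C@@]3(C)CC=C(C)CC[C@@H]3[C@@]12O | intermediate
26 | 17-(tert-butyldimethylsilyloxy)-4α-(trimethylsilyloxy)-19-norcyath-12-en-20-amide | NC(=O)C[C@H]1CC[C@]2(CO[Si](C)(C)C(C)(C)C)CC[C@@]3(C)CC=C(C)CC[C@@H]3[C@@]12O[Si](C)(C)C | intermediate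
27 | 17-(tert-butyldimethylsilyloxy)-12β,13β-epoxy-4α-(trimethylsilyloxy)-19-norcyathan-20-amide (key-step precursor) | NC(=O)C[C@H]1CC[C@]2(CO[Si](C)(C)C(C)(C)C)CC[C@@]3(C)C[C@H]4O[C@@]4(C)CC[C@@H]3[C@@]12O[Si](C)(C)C | intermediate
28 | N-iodo derivative of amide 27 | INC(=O)C[C@H]1CC[C@]2(CO[Si](C)(C)C(C)(C)C)CC[C@@]3(C)C[C@H]4O[C@@]4(C)CC[C@@H]3[C@@]12O[Si](C)(C)C | intermediate
29 | 2-iodo derivative of amide 27 (C-2 epimers) | NC(=O)C[C@H]1C(I)C[C@]2(CO[Si](C)(C)C(C)(C)C)CC[C@@]3(C)C[C@H]4O[C@@]4(C)CC[C@@H]3[C@@]12O[Si](C)(C)C | intermediate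
30 | iminolactone (20-imino analogue of lactone 31, 2β-O–C(=NH)) | C1C(=N)O[C@H]2C[C@]3(CO[Si](C)(C)C(C)(C)C)CC[C@@]4(C)C[C@H]5O[C@@]5(C)CC[C@@H]4[C@@]3(O[Si](C)(C)C)[C@@H]12 | intermediate
31 | 17-(tert-butyldimethylsilyloxy)-12β,13β-epoxy-4α-(trimethylsilyloxy)-19-norcyathan-20,2β-olide (key-step product, cis-fused lactone) | C1C(=O)O[C@H]2C[C@]3(CO[Si](C)(C)C(C)(C)C)CC[C@@]4(C)C[C@H]5O[C@@]5(C)CC[C@@H]4[C@@]3(O[Si](C)(C)C)[C@@H]12 | intermediate
32 | lithium enolate of lactone 31 | C1=C(O[Li])O[C@H]2C[C@]3(CO[Si](C)(C)C(C)(C)C)CC[C@@]4(C)C[C@H]5O[C@@]5(C)CC[C@@H]4[C@@]3(O[Si](C)(C)C)[C@@H]12 | intermediate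
33 | 19-(dimethylamino) derivative: 17-(tert-butyldimethylsilyloxy)-19-(dimethylamino)-12β,13β-epoxy-4α-(trimethylsilyloxy)cyathan-20,2β-olide (C-18 epimers) | CN(C)CC1C(=O)O[C@H]2C[C@]3(CO[Si](C)(C)C(C)(C)C)CC[C@@]4(C)C[C@H]5O[C@@]5(C)CC[C@@H]4[C@@]3(O[Si](C)(C)C)[C@@H]12 | intermediate
34 | methiodide of 33 (trimethylammonium iodide) | C[N+](C)(C)CC1C(=O)O[C@H]2C[C@]3(CO[Si](C)(C)C(C)(C)C)CC[C@@]4(C)C[C@H]5O[C@@]5(C)CC[C@@H]4[C@@]3(O[Si](C)(C)C)[C@@H]12.[I-] | intermediate
35 | 17-(tert-butyldimethylsilyloxy)-12β,13β-epoxy-4α-(trimethylsilyloxy)cyath-18(19)-en-20,2β-olide | C=C1C(=O)O[C@H]2C[C@]3(CO[Si](C)(C)C(C)(C)C)CC[C@@]4(C)C[C@H]5O[C@@]5(C)CC[C@@H]4[C@@]3(O[Si](C)(C)C)[C@@H]12 | intermediate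
36 | 12β,13β-epoxy-4α,17-dihydroxycyath-18(19)-en-20,2β-olide | C=C1C(=O)O[C@H]2C[C@]3(CO)CC[C@@]4(C)C[C@H]5O[C@@]5(C)CC[C@@H]4[C@@]3(O)[C@@H]12 | intermediate
37 | 17-acetoxy-12β,13β-epoxy-4α-hydroxycyath-18(19)-en-20,2β-olide (CNP0214540.1) | C=C1C(=O)O[C@H]2C[C@]3(COC(C)=O)CC[C@@]4(C)C[C@H]5O[C@@]5(C)CC[C@@H]4[C@@]3(O)[C@@H]12 | target

Total step count: 18. Longest linear sequence: 18 steps (1 → 37).

Steps most likely to fail

Step 15 (key step). Three processes can divert it: the primary amide may undergo a Hofmann-type rearrangement at the hypervalent iodine reagent, the epoxide may be opened by iodide or acid, or hydrogen may be taken from C-5 instead of C-2. Fallback: the C-2 oxygen is put in before ring A exists, by enamine catalysis. Setting out from aldehyde 20, D-proline-catalysed α-aminoxylation with nitrosobenzene gives the α-anilinooxy aldehyde F1, which is olefinated in the same flask with 21 (LiCl, DBU) to the γ-anilinooxy enoate F2. N–O cleavage (Zn, AcOH) gives the γ-hydroxy enoate F3, and TESCl/imidazole gives its triethylsilyl ether F4. SmI2 cyclisation under the conditions of step 11 gives the tricyclic ester F5. PPTS in MeOH removes the triethylsilyl group and the cis γ-hydroxy ester closes to the hydroxy lactone F6. Silylation as in step 13 gives the TMS ether F7, and epoxidation as in step 14 returns to lactone 31.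

Step 11. The ketyl may bond on the axial face (cis-fused hydrindane), the ester arm may end up syn to the hydroxyl, or the hindered ketone may simply be reduced. Fallback: ring A is closed by a polar allylsilane addition. Setting out from aldehyde 20, Wittig reaction with Ph3P=CHCH2SiMe3 gives the allylsilane F8. Intramolecular Hosomi–Sakurai addition to the ketone (BF3·OEt2, CH2Cl2, −78 °C) gives the 3-vinyl carbinol F9; its relative configuration can be steered by changing from Lewis-acid to fluoride activation. Hydroboration of the vinyl group (9-BBN; then NaOH, H2O2) gives the primary alcohol F10. Oxidation (TEMPO, PhI(OAc)2, MeCN/H2O) gives the acid F11, and mixed-anhydride amidation (ClCO2Et, Et3N; then NH3) returns to hydroxy amide 25.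

Step 5. The equilibrium at the ring fusion may leave too little trans-fused ketone, so that enrichment needs many recycles. Fallback: the ring fusion is set kinetically by hydrogen-atom transfer. Setting out from ketone 9, Tf2O with 2,6-di-tert-butyl-4-methylpyridine gives the more substituted enol triflate F12. Pd(OAc)2/PPh3-catalysed reduction with HCO2H/Bu3N gives the triene F13, and mCPBA epoxidises its only trisubstituted alkene to F14. Ring-closing metathesis as in step 5 gives the bicyclic epoxide F15. Cp2TiCl (trivalent titanium, from Cp2TiCl2 and Zn) with 1,4-cyclohexadiene opens the epoxide to the tertiary ring-fusion radical, which should take hydrogen on the face away from the angular methyl to give the trans-fused alcohol F16. Dess–Martin oxidation returns to ketone 11.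

Further compounds
F1 | step 15 | (S)-α-anilinooxy derivative of aldehyde 20 | O=C1[C@](CO[Si](C)(C)C(C)(C)C)(C[C@H](ONc2ccccc2)C=O)CC[C@@]3(C)CC=C(C)CC[C@@H]31
F2 | step 15 | γ-anilinooxy analogue of enoate 23 | O=C1[C@](CO[Si](C)(C)C(C)(C)C)(C[C@H](ONc2ccccc2)/C=C/C(=O)OCC)CC[C@@]3(C)CC=C(C)CC[C@@H]31
F3 | step 15 | γ-hydroxy analogue of enoate 23 | O=C1[C@](CO[Si](C)(C)C(C)(C)C)(C[C@H](O)/C=C/C(=O)OCC)CC[C@@]2(C)CC=C(C)CC[C@@H]21
F4 | step 15 | γ-(triethylsilyloxy) analogue of enoate 23 | O=C1[C@](CO[Si](C)(C)C(C)(C)C)(C[C@H](O[Si](CC)(CC)CC)/C=C/C(=O)OCC)CC[C@@]2(C)CC=C(C)CC[C@@H]21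
F5 | step 15 | ethyl 17-(tert-butyldimethylsilyloxy)-4α-hydroxy-2β-(triethylsilyloxy)-19-norcyath-12-en-20-oate | CCOC(=O)C[C@H]1[C@@H](O[Si](CC)(CC)CC)C[C@]2(CO[Si](C)(C)C(C)(C)C)CC[C@@]3(C)CC=C(C)CC[C@@H]3[C@@]12O
F6 | step 15 | 17-(tert-butyldimethylsilyloxy)-4α-hydroxy-19-norcyath-12-en-20,2β-olide | C1C(=O)O[C@H]2C[C@]3(CO[Si](C)(C)C(C)(C)C)CC[C@@]4(C)CC=C(C)CC[C@@H]4[C@@]3(O)[C@@H]12
F7 | step 15 | 17-(tert-butyldimethylsilyloxy)-4α-(trimethylsilyloxy)-19-norcyath-12-en-20,2β-olide | C1C(=O)O[C@H]2C[C@]3(CO[Si](C)(C)C(C)(C)C)CC[C@@]4(C)CC=C(C)CC[C@@H]4[C@@]3(O[Si](C)(C)C)[C@@H]12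
F8 | step 11 | allylsilane from aldehyde 20 (2-[5-(trimethylsilyl)pent-3-en-1-yl] ketone) | O=C1[C@](CO[Si](C)(C)C(C)(C)C)(CCC=CC[Si](C)(C)C)CC[C@@]2(C)CC=C(C)CC[C@@H]21
F9 | step 11 | 17-(tert-butyldimethylsilyloxy)-3β-vinyl tricyclic 4α-carbinol (19,20-dinorcyatha-12,18-dien-4α-ol numbering of the vinyl as C-18/C-20) | C=C[C@H]1CC[C@]2(CO[Si](C)(C)C(C)(C)C)CC[C@@]3(C)CC=C(C)CC[C@@H]3[C@@]12O
F10 | step 11 | 17-(tert-butyldimethylsilyloxy)-19-norcyath-12-ene-4α,20-diol | OCC[C@H]1CC[C@]2(CO[Si](C)(C)C(C)(C)C)CC[C@@]3(C)CC=C(C)CC[C@@H]3[C@@]12O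
F11 | step 11 | 17-(tert-butyldimethylsilyloxy)-4α-hydroxy-19-norcyath-12-en-20-oic acid | OC(=O)C[C@H]1CC[C@]2(CO[Si](C)(C)C(C)(C)C)CC[C@@]3(C)CC=C(C)CC[C@@H]3[C@@]12O
F12 | step 5 | (S)-6-methyl-2-(3-methylbut-3-en-1-yl)-6-(prop-2-en-1-yl)cyclohex-1-en-1-yl trifluoromethanesulfonate | O=S(=O)(OC1=C(CCC(C)=C)[C@](C)(CC=C)CCC1)C(F)(F)F
F13 | step 5 | (S)-6-methyl-1-(3-methylbut-3-en-1-yl)-6-(prop-2-en-1-yl)cyclohex-1-ene | C1=C(CCC(C)=C)[C@](C)(CC=C)CCC1
F14 | step 5 | 1,2-epoxide of F13 (epoxide epimers) | C=C(C)CCC12OC1CCC[C@@]2(C)CC=C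
F15 | step 5 | (4aS)-1,9a-epoxy-4a,7-dimethyl-2,3,4,4a,5,8,9,9a-octahydro-1H-benzo[7]annulene (epoxide epimers) | CC1=CC[C@]2(C)CCCC3OC23CC1
F16 | step 5 | (4aS,9aS)-4a,7-dimethyl-2,3,4,4a,5,8,9,9a-octahydro-1H-benzo[7]annulen-1-ol (C-1 epimers) | OC1CCC[C@@]2(C)CC=C(C)CC[C@@H]21
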